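**Target:** CNP0176653.1, (2E,6E)-9-[(2R)-6-hydroxy-2,8-dimethyl-3,4-dihydro-2H-chromen-2-yl]-2,6-dimethylnona-2,6-dienoic acid (C22H30O4; one stereocentre, C2 = R; both side-chain alkenes E).

**Retrosynthetic overview**
1. Target 8 ⇐ bromo ester 6: one-pot ArBr → ArOH (Pd, KOH) and ester hydrolysis; the bromine is a latent 6-OH that also blocks the para position.
2. 6 ⇐ bromochromane 4 + methyl methacrylate 5: cross-metathesis at the isopropylidene terminus builds the (E)-2-methylenoate end.
3. 4 ⇐ farnesylphenol 3: cyclase-like, enantioselective proton-initiated closure of the phenol oxygen onto C3' of the proximal alkene; sets C2 (R).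
4. 3 ⇐ 4-bromo-2-methylphenol 1 + (2E,6E)-farnesol 2: ortho-C-farnesylation.
5. Ring order: the arene is bought; the dihydropyran ring is the only ring made (step 2).

Assumption: the sense of induction of the confined chiral acid in step 2 cannot be predicted with certainty; the catalyst enantiomer that gives the (2R)-chromane is used and is written below as the (S,S)-catalyst (its mirror image is equally accessible from (R)-BINOL).

**Step 1**
Reactants: 1 4-bromo-2-methylphenol; 2 (2E,6E)-farnesol
Product: 3 4-bromo-2-methyl-6-[(2E,6E)-3,7,11-trimethyldodeca-2,6,10-trien-1-yl]phenol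
Conditions: acidic Al2O3 (Brockmann activity 1), 1,2-dichloroethane, reflux, 24 h; chromatography to remove any non-phenolic cyclized material
Reagents that add atoms: none
Why: Alumina-directed Friedel–Crafts ortho-allylation: the surface-bound phenol is alkylated by the adjacent ionised allylic alcohol at its only free ortho position (para is blocked by Br), with linear regiochemistry and retention of the (2E) geometry; no stereocentre is formed.

**Step 2**
Reactants: 3 4-bromo-2-methyl-6-[(2E,6E)-3,7,11-trimethyldodeca-2,6,10-trien-1-yl]phenol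
Product: 4 (2R)-6-bromo-2-[(3E)-4,8-dimethylnona-3,7-dien-1-yl]-2,8-dimethyl-3,4-dihydro-2H-chromene
Conditions: (S,S)-IDPi (confined imidodiphosphorimidate Brønsted acid from two 3,3'-diaryl-(S)-BINOL units, N-SO2CF3 groups on phosphorus; 5 mol%), cyclohexane, 50 °C, 48 h
Reagents that add atoms: none
Why: Proposed new method: the confined acid hydrogen-bonds the phenol OH and protonates C2' of the adjacent (E)-trisubstituted alkene while the phenol oxygen closes onto C3' in a concerted, asynchronous Markovnikov hydroalkoxylation (the chemical counterpart of tocopherol cyclase), the chiral pocket selecting C–O bond formation on the Re face of C3', which gives the 2R quaternary ether; the distal alkenes have no internal nucleophile placed for this concerted path, and the non-polar solvent disfavours free-cation polyene cyclization; the closest known reaction types are IDPi-catalysed asymmetric intramolecular hydroalkoxylation of unactivated alkenols and auxiliary-directed biomimetic chromanol cyclization.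

**Step 3**
Reactants: 4 (2R)-6-bromo-2-[(3E)-4,8-dimethylnona-3,7-dien-1-yl]-2,8-dimethyl-3,4-dihydro-2H-chromene; 5 methyl methacrylate
Product: 6 methyl (2E,6E)-9-[(2R)-6-bromo-2,8-dimethyl-3,4-dihydro-2H-chromen-2-yl]-2,6-dimethylnona-2,6-dienoate
Conditions: second-generation Hoveyda–Grubbs catalyst RuCl2(H2IMes)(=CH-C6H4-2-OiPr) (5 mol%), methyl methacrylate (10 equiv), 1,4-benzoquinone (10 mol%), dimethyl carbonate, 80 °C, argon sweep
Reagents that add atoms: none
Why: Olefin cross-metathesis of a terpenoid isopropylidene terminus with methyl methacrylate, driven by loss of isobutene, gives the thermodynamically preferred (E)-trisubstituted enoate; the gem-dimethyl terminus should react ahead of the more encumbered internal trisubstituted alkene, and the aryl bromide and C2 stereocentre are untouched.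

**Step 4**
Reactants: 6 methyl (2E,6E)-9-[(2R)-6-bromo-2,8-dimethyl-3,4-dihydro-2H-chromen-2-yl]-2,6-dimethylnona-2,6-dienoate
Product: 8 (2E,6E)-9-[(2R)-6-hydroxy-2,8-dimethyl-3,4-dihydro-2H-chromen-2-yl]-2,6-dimethylnona-2,6-dienoic acid, via dipotassium phenoxide carboxylate 7 (not isolated)
Conditions: Pd2(dba)3 (2 mol%), tBuXPhos (8 mol%), KOH (6 equiv), degassed 1,4-dioxane/H2O 1:1, 100 °C, argon; then 1 M HCl to pH 3, 0 °C
Reagents that add atoms: potassium hydroxide, [K+].[OH-]
Why: Palladium-catalysed hydroxylation of the electron-rich aryl bromide (oxidative addition to zerovalent palladium, bromide/hydroxide exchange, C–O reductive elimination from the bulky biarylphosphine complex) runs in the same hot aqueous KOH that saponifies the methyl ester, and acidification releases the chromanol acid; the alkenes and the quaternary C2 stereocentre are inert to these conditions.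

**Compound list**
1 | 4-bromo-2-methylphenol | Cc1cc(Br)ccc1O | starting material
2 | (2E,6E)-farnesol, (2E,6E)-3,7,11-trimethyldodeca-2,6,10-trien-1-ol | CC(C)=CCC/C(C)=C/CC/C(C)=C/CO | starting material
3 | 4-bromo-2-methyl-6-[(2E,6E)-3,7,11-trimethyldodeca-2,6,10-trien-1-yl]phenol | CC(C)=CCC/C(C)=C/CC/C(C)=C/Cc1cc(Br)cc(C)c1O | intermediate
4 | (2R)-6-bromo-2-[(3E)-4,8-dimethylnona-3,7-dien-1-yl]-2,8-dimethyl-3,4-dihydro-2H-chromene | CC(C)=CCC/C(C)=C/CC[C@]1(C)CCc2cc(Br)cc(C)c2O1 | intermediate
5 | methyl methacrylate | C=C(C)C(=O)OC | starting material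
6 | methyl (2E,6E)-9-[(2R)-6-bromo-2,8-dimethyl-3,4-dihydro-2H-chromen-2-yl]-2,6-dimethylnona-2,6-dienoate | COC(=O)/C(C)=C/CC/C(C)=C/CC[C@]1(C)CCc2cc(Br)cc(C)c2O1 | intermediate
7 | dipotassium (2E,6E)-9-[(2R)-2,8-dimethyl-6-oxido-3,4-dihydro-2H-chromen-2-yl]-2,6-dimethylnona-2,6-dienoate | C/C(=C\CC[C@]1(C)CCc2cc([O-])cc(C)c2O1)CC/C=C(\C)C(=O)[O-].[K+].[K+] | intermediate
8 | (2E,6E)-9-[(2R)-6-hydroxy-2,8-dimethyl-3,4-dihydro-2H-chromen-2-yl]-2,6-dimethylnona-2,6-dienoic acid | C/C(=C\CC[C@]1(C)CCc2cc(O)cc(C)c2O1)CC/C=C(\C)C(=O)O | target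

**Total step count:** 4. **Longest linear sequence:** 4 (1 + 2 → 3 → 4 → 6 → 8).

**Steps most likely to fail, with fallbacks**

Step 2 (asymmetric cyclization) is the largest risk. The enantioselectivity is unproven for an aryl-OH nucleophile with a trisubstituted alkene, and protonation of a distal alkene could start polyene cyclization. The fallback sets out from 3 and gives up catalyst control in favour of resolution. Closing the ring with p-TsOH·H2O (10 mol%) in CH2Cl2 at room temperature gives racemic 6-bromo-2-[(3E)-4,8-dimethylnona-3,7-dien-1-yl]-2,8-dimethyl-3,4-dihydro-2H-chromene F3. Preparative HPLC on a cellulose tris(3,5-dimethylphenylcarbamate) phase then separates the enantiomers, and the (2R)-enantiomer is compound 4, where the route resumes.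

Step 3 (cross-metathesis) may also cut the internal trisubstituted alkene and give truncated products. The fallback sets out from 4 and builds the acid terminus by allylic oxidation instead. SeO2 (0.5 equiv), t-BuOOH and catalytic salicylic acid in CH2Cl2 oxidize the terminal (E)-methyl group to (2E,6E)-9-[(2R)-6-bromo-2,8-dimethyl-3,4-dihydro-2H-chromen-2-yl]-2,6-dimethylnona-2,6-dien-1-ol F4. MnO2 in CH2Cl2 gives (2E,6E)-9-[(2R)-6-bromo-2,8-dimethyl-3,4-dihydro-2H-chromen-2-yl]-2,6-dimethylnona-2,6-dienal F5. Pinnick oxidation (NaClO2, NaH2PO4, 2-methyl-2-butene, t-BuOH/H2O) gives (2E,6E)-9-[(2R)-6-bromo-2,8-dimethyl-3,4-dihydro-2H-chromen-2-yl]-2,6-dimethylnona-2,6-dienoic acid F6. Under the step 4 conditions F6 gives compound 7, where the route resumes, and acidification gives 8.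

Step 1 (ortho-farnesylation) may give a low yield with the deactivated bromophenol, partial E/Z scrambling through the allyl cation, or premature racemic ring closure. The fallback sets out from 1 and 2 and replaces the cationic Friedel–Crafts reaction with SN2 C-alkylation of a phenoxide. PBr3 in Et2O at −10 °C converts 2 into (2E,6E)-farnesyl bromide F1. NaH in toluene converts 1 into sodium 4-bromo-2-methylphenoxide F2. Stirring the suspended tight ion pair F2 with F1 in toluene at room temperature gives ortho-C-alkylation without an allyl cation, so the (2E) geometry is kept; this is compound 3, where the route resumes.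

**Further compounds**
F1 | step 1 | (2E,6E)-farnesyl bromide | CC(C)=CCC/C(C)=C/CC/C(C)=C/CBr
F2 | step 1 | sodium 4-bromo-2-methylphenoxide | Cc1cc(Br)ccc1[O-].[Na+]
F3 | step 2 | racemic 6-bromo-2-[(3E)-4,8-dimethylnona-3,7-dien-1-yl]-2,8-dimethyl-3,4-dihydro-2H-chromene | CC(C)=CCC/C(C)=C/CCC1(C)CCc2cc(Br)cc(C)c2O1
F4 | step 3 | (2E,6E)-9-[(2R)-6-bromo-2,8-dimethyl-3,4-dihydro-2H-chromen-2-yl]-2,6-dimethylnona-2,6-dien-1-ol | OC/C(C)=C/CC/C(C)=C/CC[C@]1(C)CCc2cc(Br)cc(C)c2O1
F5 | step 3 | (2E,6E)-9-[(2R)-6-bromo-2,8-dimethyl-3,4-dihydro-2H-chromen-2-yl]-2,6-dimethylnona-2,6-dienal | O=C/C(C)=C/CC/C(C)=C/CC[C@]1(C)CCc2cc(Br)cc(C)c2O1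
F6 | step 3 | (2E,6E)-9-[(2R)-6-bromo-2,8-dimethyl-3,4-dihydro-2H-chromen-2-yl]-2,6-dimethylnona-2,6-dienoic acid | OC(=O)/C(C)=C/CC/C(C)=C/CC[C@]1(C)CCc2cc(Br)cc(C)c2O1
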